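**Retrosynthetic overview**

1. Target 17 ⇐ 16 ⇐ 15 by hydrogenolysis of four benzyl ethers and methanolysis of one acetate. No ring is formed at any stage: ring A (the resorcylate ring) and ring B (the resorcinol ring) both come from the same bought arene 1.
2. 15 ⇐ aroyl bromide 13 + butanal 6 + olefin 4. The bond between the ester-bearing methine carbon C8' and the neighbouring chain methylene C7' of the ring-B chain is made by a nickel-catalysed enantioconvergent hydroalkylation, which in one operation joins the two halves, completes the ester and sets C8' as (R).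
3. Enabling feature: C8' is a dialkyl carbinol ester carbon whose two carbon arms (a propyl group and the unbranched C1'–C7' heptamethylene chain to ring B) carry no functionality. It therefore maps onto an aldehyde carbon (butanal), an acyl bromide (ring A) and a terminal olefin (the C6'=C7' end of 4).
4. 13 ⇐ acid 11 ⇐ Vilsmeier formylation and Pinnick oxidation at the ring-A carbon between the chain and a benzyloxy group ⇐ (S)-acetate 8 ⇐ the same hydroalkylation of the same olefin 4 with acetyl bromide and butanal, using the antipodal ligand (C8, S).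
5. 4 ⇐ 3,5-bis(benzyloxy)benzyl bromide 1 + hex-5-enyl Grignard (copper catalysis). The target is thus assembled as a pseudo-dimer of one alkylresorcinol monomer, echoing the presumed biosynthetic esterification of two such units.

Key step: step 6

Assumption: L is a C2-symmetric bis(oxazoline) ligand and ent-L its mirror image; the sense of induction is taken to be the same for the acetate electrophile (step 2) and the aroate electrophile (step 6), so that L should give the (S) ester and ent-L the (R) ester, to be confirmed on the alcohol derived from 8 through its Mosher esters.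

**Step 1**
Reactants: 1 3,5-bis(benzyloxy)benzyl bromide; 2 6-bromohex-1-ene
Product: 4 1,3-bis(benzyloxy)-5-(hept-6-en-1-yl)benzene, via hex-5-en-1-ylmagnesium bromide 3 (not isolated)
Conditions: 2, Mg, THF, rt → 40 °C; then added to 1, Li2CuCl4 (3 mol %), THF, −20 °C → rt
Reagents that add atoms: magnesium, [Mg] (enters intermediate 3 only)
Why: Copper-catalysed Kochi-type C(sp3)–C(sp3) cross-coupling of a primary alkyl Grignard reagent with a benzylic bromide, the classical entry to 5-alkylresorcinol ethers, should leave the terminal olefin and the benzyl ethers untouched.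

**Step 2**
Reactants: 4 1,3-bis(benzyloxy)-5-(hept-6-en-1-yl)benzene; 5 acetyl bromide; 6 butanal
Product: 8 (8S)-1-[3,5-bis(benzyloxy)phenyl]undecan-8-yl acetate, via rac-1-bromobutyl acetate 7 (not isolated)
Conditions: 5, 6, CH2Cl2, 0 °C → rt, evaporate; then 4, NiBr2·glyme (10 mol %), L (12 mol %), (EtO)3SiH, K3PO4·H2O, THF/DMA, rt
Reagents that add atoms: none
Why: Acetyl bromide adds across the aldehyde C=O to give the racemic 1-bromoalkyl ester, which should undergo nickel-hydride enantioconvergent hydroalkylation of the terminal olefin (anti-Markovnikov alkylnickel, stereoablative α-acyloxyalkyl radical), the (S) configuration at C8 being set by the chiral ligand L alone.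

**Step 3**
Reactants: 8 (8S)-1-[3,5-bis(benzyloxy)phenyl]undecan-8-yl acetate
Product: 10 (8S)-1-[3,5-bis(benzyloxy)-2-formylphenyl]undecan-8-yl acetate, via aryl iminium dichlorophosphate 9 (not isolated)
Conditions: POCl3, DMF, 0 → 60 °C; then aq. NaOAc, rt
Reagents that add atoms: N,N-dimethylformamide, CN(C)C=O (formyl carbon); water, O (formyl oxygen); phosphoryl chloride, O=P(Cl)(Cl)Cl (counter-ion of intermediate 9 only)
Why: Vilsmeier–Haack formylation of a 3,5-dialkoxyalkylbenzene should go to the ring carbon flanked by the chain and one benzyloxy group and para to the other, the carbon between the two benzyloxy groups being more hindered, while the acetate and the stereocentre are inert.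

**Step 4**
Reactants: 10 (8S)-1-[3,5-bis(benzyloxy)-2-formylphenyl]undecan-8-yl acetate
Product: 11 2-[(8S)-8-acetoxyundecyl]-4,6-bis(benzyloxy)benzoic acid
Conditions: NaClO2, NaH2PO4, 2-methylbut-2-ene, t-BuOH/THF/H2O, 0 °C → rt
Reagents that add atoms: sodium chlorite, [Na+].[O-]Cl=O
Why: Pinnick oxidation converts the hindered aryl aldehyde into the acid under mildly acidic conditions, the olefin scavenger intercepting hypochlorous acid before it can chlorinate the electron-rich ring.

**Step 5**
Reactants: 11 2-[(8S)-8-acetoxyundecyl]-4,6-bis(benzyloxy)benzoic acid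
Product: 13 2-[(8S)-8-acetoxyundecyl]-4,6-bis(benzyloxy)benzoyl bromide, via sodium carboxylate 12 (not isolated)
Conditions: NaH (1.0 equiv), THF, 0 °C, evaporate; then (COBr)2, DMF (cat.), CH2Cl2, 0 °C → rt; filter, evaporate, use crude
Reagents that add atoms: sodium hydride, [Na+].[H-] (sodium of intermediate 12); oxalyl bromide, O=C(Br)C(=O)Br (bromine of 13)
Why: Acyl bromide formation from a carboxylate salt and oxalyl bromide under Vilsmeier-type DMF catalysis should release only NaBr, CO and CO2, so that no HBr is present to cleave the benzyl ethers or the acetate.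

**Step 6**
Reactants: 13 2-[(8S)-8-acetoxyundecyl]-4,6-bis(benzyloxy)benzoyl bromide; 6 butanal; 4 1,3-bis(benzyloxy)-5-(hept-6-en-1-yl)benzene
Product: 15 (8R)-1-[3,5-bis(benzyloxy)phenyl]undecan-8-yl 2-[(8S)-8-acetoxyundecyl]-4,6-bis(benzyloxy)benzoate, via 1-bromobutyl aroate 14 (not isolated)
Conditions: 6, ZnBr2 (2 mol %), CH2Cl2, 0 °C → rt, evaporate; then 4, NiBr2·glyme (10 mol %), ent-L (12 mol %), (EtO)3SiH, K3PO4·H2O, THF/DMA, rt
Reagents that add atoms: none
Why: The acyl bromide 13 adds across the C=O of butanal to give the 1-bromobutyl aroate 14 as both epimers at the bromine-bearing carbon; a bis(oxazoline)nickel hydride formed from NiBr2·glyme, the silane and the phosphate inserts the terminal olefin of 4 in the anti-Markovnikov sense, a monovalent nickel species abstracts bromine from 14 to give a planar α-aroyloxybutyl radical, and capture of this radical followed by reductive elimination from trivalent nickel forges the bond between the ester-bearing methine carbon and the terminal chain carbon. The closest known reaction type is the nickel-catalysed enantioconvergent hydroalkylation of terminal olefins with racemic 1-bromoalkyl esters, including its four-component aldehyde/acyl bromide/olefin/hydrosilane form. No ring is closed. The new (R) stereocentre is set by the chiral ligand ent-L alone (catalyst control, both epimers of 14 converging through the radical while the ester carbonyl oxygen binds nickel in the selectivity-determining step), the (S) acetate centre being too remote to interfere. The step needs linear regioselectivity, secured by the unbranched monosubstituted olefin whose nearest aryl group lies five methylenes away, and chemoselectivity for the single C(sp3)–Br bond, secured because the benzyl ethers, the acetate and the aroate are inert to nickel hydride at room temperature.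

**Step 7**
Reactants: 15 (8R)-1-[3,5-bis(benzyloxy)phenyl]undecan-8-yl 2-[(8S)-8-acetoxyundecyl]-4,6-bis(benzyloxy)benzoate
Product: 16 (8R)-1-[3,5-bis(benzyloxy)phenyl]undecan-8-yl 2,4-bis(benzyloxy)-6-[(8S)-8-hydroxyundecyl]benzoate
Conditions: K2CO3 (cat.), MeOH/THF, rt
Reagents that add atoms: none
Why: Base-catalysed transesterification should remove the unhindered secondary acetate while the benzoate, shielded on both ortho positions by the chain and a benzyloxy group, resists attack at its carbonyl, and neither carbinol centre can epimerise.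

**Step 8**
Reactants: 16 (8R)-1-[3,5-bis(benzyloxy)phenyl]undecan-8-yl 2,4-bis(benzyloxy)-6-[(8S)-8-hydroxyundecyl]benzoate
Product: 17 (8R)-1-(3,5-dihydroxyphenyl)undecan-8-yl 2,4-dihydroxy-6-[(8S)-8-hydroxyundecyl]benzoate
Conditions: H2 (1 atm), Pd/C (10 wt %), EtOAc/MeOH, rt
Reagents that add atoms: none
Why: Catalytic hydrogenolysis should cleave the four aryl benzyl ethers, whereas the ester C–O bond sits on a non-benzylic secondary carbon and no other reducible group is present.

**Compound list**

1 | 3,5-bis(benzyloxy)benzyl bromide | BrCc1cc(OCc2ccccc2)cc(OCc2ccccc2)c1 | starting material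
2 | 6-bromohex-1-ene | C=CCCCCBr | starting material
3 | hex-5-en-1-ylmagnesium bromide | C=CCCCC[Mg]Br | intermediate
4 | 1,3-bis(benzyloxy)-5-(hept-6-en-1-yl)benzene | C=CCCCCCc1cc(OCc2ccccc2)cc(OCc2ccccc2)c1 | intermediate
5 | acetyl bromide | CC(=O)Br | starting material
6 | butanal | CCCC=O | starting material
7 | rac-1-bromobutyl acetate | CCCC(Br)OC(C)=O | intermediate
8 | (8S)-1-[3,5-bis(benzyloxy)phenyl]undecan-8-yl acetate | CCC[C@H](OC(C)=O)CCCCCCCc1cc(OCc2ccccc2)cc(OCc2ccccc2)c1 | intermediate
9 | {2-[(8S)-8-acetoxyundecyl]-4,6-bis(benzyloxy)phenyl}methylidene(dimethyl)ammonium dichlorophosphate | CCC[C@H](OC(C)=O)CCCCCCCc1cc(OCc2ccccc2)cc(OCc2ccccc2)c1C=[N+](C)C.[O-]P(=O)(Cl)Cl | intermediate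
10 | (8S)-1-[3,5-bis(benzyloxy)-2-formylphenyl]undecan-8-yl acetate | CCC[C@H](OC(C)=O)CCCCCCCc1cc(OCc2ccccc2)cc(OCc2ccccc2)c1C=O | intermediate
11 | 2-[(8S)-8-acetoxyundecyl]-4,6-bis(benzyloxy)benzoic acid | CCC[C@H](OC(C)=O)CCCCCCCc1cc(OCc2ccccc2)cc(OCc2ccccc2)c1C(=O)O | intermediate
12 | sodium 2-[(8S)-8-acetoxyundecyl]-4,6-bis(benzyloxy)benzoate | CCC[C@H](OC(C)=O)CCCCCCCc1cc(OCc2ccccc2)cc(OCc2ccccc2)c1C(=O)[O-].[Na+] | intermediate
13 | 2-[(8S)-8-acetoxyundecyl]-4,6-bis(benzyloxy)benzoyl bromide | CCC[C@H](OC(C)=O)CCCCCCCc1cc(OCc2ccccc2)cc(OCc2ccccc2)c1C(=O)Br | intermediate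
14 | 1-bromobutyl 2-[(8S)-8-acetoxyundecyl]-4,6-bis(benzyloxy)benzoate (both epimers at the bromine-bearing carbon) | CCC[C@H](OC(C)=O)CCCCCCCc1cc(OCc2ccccc2)cc(OCc2ccccc2)c1C(=O)OC(Br)CCC | intermediate
15 | (8R)-1-[3,5-bis(benzyloxy)phenyl]undecan-8-yl 2-[(8S)-8-acetoxyundecyl]-4,6-bis(benzyloxy)benzoate | CCC[C@H](OC(C)=O)CCCCCCCc1cc(OCc2ccccc2)cc(OCc2ccccc2)c1C(=O)O[C@H](CCC)CCCCCCCc1cc(OCc2ccccc2)cc(OCc2ccccc2)c1 | intermediate
16 | (8R)-1-[3,5-bis(benzyloxy)phenyl]undecan-8-yl 2,4-bis(benzyloxy)-6-[(8S)-8-hydroxyundecyl]benzoate | CCC[C@H](O)CCCCCCCc1cc(OCc2ccccc2)cc(OCc2ccccc2)c1C(=O)O[C@H](CCC)CCCCCCCc1cc(OCc2ccccc2)cc(OCc2ccccc2)c1 | intermediate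
17 | (8R)-1-(3,5-dihydroxyphenyl)undecan-8-yl 2,4-dihydroxy-6-[(8S)-8-hydroxyundecyl]benzoate | CCC[C@H](O)CCCCCCCc1cc(O)cc(O)c1C(=O)O[C@H](CCC)CCCCCCCc1cc(O)cc(O)c1 | target

**Step count and risks**

Total step count: 8. Longest linear sequence: 8 (steps 1 to 8; olefin 4 from step 1 enters again in step 6).

Steps most likely to fail:

1. Step 6. The crowded, electron-rich aroyloxy group may slow bromine abstraction and radical capture so that hydrodebromination of 14 and olefin reduction take over, or it may erode the enantiocontrol; an epimer at the ester carbon could then not be separated, because the two stereocentres are far apart. The fallback moves the stereo-setting C–C coupling to the unhindered acetate series and makes the fragment union an ordinary acylation. It sets out from 4, which is coupled with 7 (from 5 and 6) under the conditions of step 2 but with ent-L, to give (8R)-1-[3,5-bis(benzyloxy)phenyl]undecan-8-yl acetate F1. Methanolysis (K2CO3, MeOH/THF) should give (8R)-1-[3,5-bis(benzyloxy)phenyl]undecan-8-ol F2. Acylation of F2 with the acyl bromide 13 (Et3N, DMAP cat., toluene, rt → 60 °C) comes back to the route at 15.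

2. Step 2. Insufficient enantioselectivity, or the unexpected sense of induction, would create a stereochemical impurity at C8 that no later step can remove. The fallback takes the centre from a bought building block. It sets out from 4, which undergoes cross-metathesis with an excess of commercial (S)-hex-1-en-3-ol (second-generation Hoveyda–Grubbs catalyst, CH2Cl2, 40 °C) to give (4S,5E)-11-[3,5-bis(benzyloxy)phenyl]undec-5-en-4-ol F3. Acetylation (Ac2O, pyridine, DMAP cat.) should give (4S,5E)-11-[3,5-bis(benzyloxy)phenyl]undec-5-en-4-yl acetate F4. Diimide reduction of the alkene (TsNHNH2, NaOAc, DME/H2O, reflux), which spares benzyl ethers and the allylic C–O bond, comes back to the route at 8.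

3. Step 5. Adventitious HBr may cleave the ortho benzyl ether or the acetate, and the crowded acyl bromide may hydrolyse or decompose on handling. The fallback avoids any acyl halide and uses acid 11 itself as the nucleophile, exploiting the opposite configurations of the two carbinol centres of the target. It sets out from 8, whose methanolysis (K2CO3, MeOH/THF) should give (8S)-1-[3,5-bis(benzyloxy)phenyl]undecan-8-ol F5. Mitsunobu esterification of F5 with acid 11 (PPh3, DIAD, toluene, 0 °C → rt) should proceed with inversion and comes back to the route at 15.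

**Further compounds**

F1 | step 6 | (8R)-1-[3,5-bis(benzyloxy)phenyl]undecan-8-yl acetate | CCC[C@@H](OC(C)=O)CCCCCCCc1cc(OCc2ccccc2)cc(OCc2ccccc2)c1
F2 | step 6 | (8R)-1-[3,5-bis(benzyloxy)phenyl]undecan-8-ol | CCC[C@@H](O)CCCCCCCc1cc(OCc2ccccc2)cc(OCc2ccccc2)c1
F3 | step 2 | (4S,5E)-11-[3,5-bis(benzyloxy)phenyl]undec-5-en-4-ol | CCC[C@H](O)/C=C/CCCCCc1cc(OCc2ccccc2)cc(OCc2ccccc2)c1
F4 | step 2 | (4S,5E)-11-[3,5-bis(benzyloxy)phenyl]undec-5-en-4-yl acetate | CCC[C@H](OC(C)=O)/C=C/CCCCCc1cc(OCc2ccccc2)cc(OCc2ccccc2)c1
F5 | step 5 | (8S)-1-[3,5-bis(benzyloxy)phenyl]undecan-8-ol | CCC[C@H](O)CCCCCCCc1cc(OCc2ccccc2)cc(OCc2ccccc2)c1
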